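## Retrosynthetic overview

- The amide bonds are made last: target ⇒ diamine + 2-(trichloroacetyl)pyrrole. The two 2-aminoimidazoles (rings B and C) ⇒ bis(chloromethyl ketone) + Boc-guanidine ⇒ all-trans cyclobutane-1,2-diester.
- Enabling feature: in the cyclobutane (ring A) each of the two ring carbons that carry an imidazole is bonded to an imidazole C4, which is a carboxyl-level carbon in the precursor. Both are therefore enolisable α-carbons of like (nucleophilic) polarity, and the C2 axis through the midpoints of the two unlike ring bonds makes them equivalent. The all-trans array is the thermodynamic one, and both new centres stay epimerisable.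
- Key disconnection: the ring bond between these two carbons ⇒ intramolecular oxidative coupling of the bis-enolate of an acyclic, C2-symmetric 3,4-bis(aminomethyl)adipate.
- The adipate ⇒ ozonolytic opening of an enantiopure trans-4,5-disubstituted cyclohexene, a temporary ring that carries the only two purchased stereocentres. Overall the six-membered ring is contracted to the four-membered one; the excised alkene carbons reappear as the imidazole C4 atoms.
- Ring order: cyclohexene (bought, opened in step 4) → cyclobutane ring A (step 5) → imidazole rings B and C (step 7); the pyrroles are bought.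

Key step: step 5

Assumption: (1S,2S)-cyclohex-4-ene-1,2-dicarboxylic acid is taken as a catalogue compound; it is otherwise the known auxiliary-controlled Diels–Alder adduct of buta-1,3-diene and a dimenthyl fumarate after hydrolysis.

Remark: the polyamines 14 and 15 would be handled as trifluoroacetate salts; they are drawn and counted as free bases, and the amine base in step 10 only liberates them.

Remark on stoichiometry: every operation from step 1 to step 10 is carried out twice on a C2-symmetric substrate, so each reagent or partner that is built in is taken up twice per molecule of substrate; the equivalents are given on the Conditions lines.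

## Route

Step 1
Reactants: 1 (1S,2S)-cyclohex-4-ene-1,2-dicarboxylic acid; 2 benzylamine (two equivalents)
Product: 4 (1S,2S)-N1,N2-dibenzylcyclohex-4-ene-1,2-dicarboxamide, via diacid chloride 3 (not isolated)
Conditions: (COCl)2 (2.4 equiv), cat. DMF, CH2Cl2, 0 → 25 °C; concentrate; then 2 (2.2 equiv), Et3N (2.5 equiv), CH2Cl2, 0 → 25 °C
Reagents that add atoms: oxalyl chloride, ClC(=O)C(=O)Cl (chlorine of intermediate 3 only; none of its atoms remains in 4)
Why: Acid chloride formation at both carboxyl groups followed by Schotten–Baumann-type amidation, in which each of the two acid chloride groups of 3 takes up one molecule of benzylamine (two molecules of 2 per molecule of 1), should give the bis-amide, the trans (1S,2S) centres being the thermodynamically preferred arrangement and not expected to epimerise.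

Step 2
Reactants: 4 (1S,2S)-N1,N2-dibenzylcyclohex-4-ene-1,2-dicarboxamide
Product: 5 1,1′-[(1S,2S)-cyclohex-4-ene-1,2-diyl]bis(N-benzylmethanamine)
Conditions: LiAlH4, THF, reflux; aq. NaOH work-up
Reagents that add atoms: none
Why: LiAlH4 reduction of secondary amides to amines should leave the isolated alkene and both stereocentres untouched, and the centres thereby cease to be α to a carbonyl.

Step 3
Reactants: 5 1,1′-[(1S,2S)-cyclohex-4-ene-1,2-diyl]bis(N-benzylmethanamine)
Product: 6 di-tert-butyl N,N′-[(1S,2S)-cyclohex-4-ene-1,2-diylbis(methylene)]bis(N-benzylcarbamate)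
Conditions: Boc2O (2.4 equiv), Et3N (cat.), CH2Cl2, 25 °C
Reagents that add atoms: di-tert-butyl dicarbonate, CC(C)(C)OC(=O)OC(=O)OC(C)(C)C
Why: Carbamate formation (N-Boc protection) at both secondary amines should give fully substituted, ozone-tolerant nitrogens that carry no acidic N–H and cannot lactamise onto the esters formed next.

Step 4
Reactants: 6 di-tert-butyl N,N′-[(1S,2S)-cyclohex-4-ene-1,2-diylbis(methylene)]bis(N-benzylcarbamate)
Product: 7 dimethyl (3S,4S)-3,4-bis{[benzyl(tert-butoxycarbonyl)amino]methyl}hexanedioate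
Conditions: O3, NaOH (2.5 M in MeOH), CH2Cl2, −78 °C; then H2O, 25 °C
Reagents that add atoms: ozone, [O-][O+]=O; methanol, CO
Why: Ozonolysis in methanolic NaOH should turn both alkene carbons directly into methyl esters (the carbonyl oxide is trapped by methanol and the α-methoxy hydroperoxide dehydrated by base, the aldehyde hemiacetal is oxidised by a second molecule of ozone), giving a C2-symmetric adipate whose stereocentres are β to the esters and cannot epimerise.

Step 5
Reactants: 7 dimethyl (3S,4S)-3,4-bis{[benzyl(tert-butoxycarbonyl)amino]methyl}hexanedioate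
Product: 9 dimethyl (1S,2S,3R,4R)-3,4-bis{[benzyl(tert-butoxycarbonyl)amino]methyl}cyclobutane-1,2-dicarboxylate, via dilithium bis-enolate 8 (not isolated)
Conditions: 7 added to LiN(iPr)2 (2.3 equiv), THF, −78 °C; then CuBr2 (2.3 equiv), THF/DMF, 0.02 M, −78 → 0 °C; then NaOMe (cat.), MeOH, 25 °C
Reagents that add atoms: lithium diisopropylamide, [Li+].CC(C)[N-]C(C)C (lithium of intermediate 8 only; none of its atoms remains in 9)
Why: Inverse addition of 7 to excess LiN(iPr)2 should give the bis(ester enolate) 8, and one-electron oxidation of one enolate by divalent copper should generate an α-ester radical (or the derived α-bromo ester) that is captured by the second enolate four atoms away, a second one-electron oxidation completing the C1–C2 bond of 9 and so uniting two carbons of like, nucleophilic polarity. The closest known reaction type is the intramolecular oxidative coupling of diester and diimide bis-enolates with CuBr2, CuCl2 or I2, which turns adipic acid derivatives into trans-cyclobutane-1,2-dicarboxylic acid derivatives. Ring A closes in a 4-exo mode, favoured by the two vicinal branches at C3 and C4 of 7, which hold the two CH2CO2Me arms gauche to each other. Each new stereocentre is controlled by the neighbouring fixed centre (the ester takes the face anti to the adjacent aminomethyl arm) and by the trans preference of the two esters, and since both new centres are α to esters the closing NaOMe treatment should converge any cis isomer to the all-trans array, the most stable one, without touching the two non-enolisable centres that carry the absolute configuration. The selectivity needed is ring closure over Dieckmann condensation and over intermolecular coupling: complete bis-enolisation before warming removes the electrophilic ester, high dilution at the oxidation stage favours the intramolecular event, and the fully substituted N-benzyl-N-Boc carbamates offer neither an acidic N–H nor a nucleophilic nitrogen.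

Step 6
Reactants: 9 dimethyl (1S,2S,3R,4R)-3,4-bis{[benzyl(tert-butoxycarbonyl)amino]methyl}cyclobutane-1,2-dicarboxylate
Product: 11 di-tert-butyl N,N′-{[(1R,2R,3S,4S)-3,4-bis(chloroacetyl)cyclobutane-1,2-diyl]bis(methylene)}bis(N-benzylcarbamate), via dilithium tetrahedral adduct 10 (not isolated)
Conditions: ICH2Cl (4 equiv), MeLi·LiBr (3.6 equiv), THF/Et2O, −78 °C; then AcOH, −78 → 25 °C
Reagents that add atoms: chloroiodomethane, ClCI; methyllithium, [Li]C (lithium of intermediate 10 only)
Why: Acyl substitution of both esters by the carbenoid chloromethyllithium (one-carbon homologation to the α-chloroketone) should stop at the ketone stage because the tetrahedral lithium hemiketal 10 survives at −78 °C until the acetic acid quench, and the α-centres can only revert to the all-trans array.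

Step 7
Reactants: 11 di-tert-butyl N,N′-{[(1R,2R,3S,4S)-3,4-bis(chloroacetyl)cyclobutane-1,2-diyl]bis(methylene)}bis(N-benzylcarbamate); 12 N-Boc-guanidine
Product: 13 di-tert-butyl 4,4′-[(1S,2S,3R,4R)-3,4-bis{[benzyl(tert-butoxycarbonyl)amino]methyl}cyclobutane-1,2-diyl]bis(2-amino-1H-imidazole-1-carboxylate)
Conditions: 12 (6 equiv), NaI (cat.), DMF, 25 °C
Reagents that add atoms: none
Why: Cyclocondensation of each α-haloketone with one molecule of the mono-protected guanidine (N-alkylation, then intramolecular carbonyl condensation and dehydration to the aromatic ring, with iodide catalysis by Finkelstein exchange) should build both 2-aminoimidazoles, rings B and C, at once without touching the ring stereocentres; the Boc group is drawn on the ring nitrogen as usually assigned, and its position is immaterial because step 8 removes it.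

Step 8
Reactants: 13 di-tert-butyl 4,4′-[(1S,2S,3R,4R)-3,4-bis{[benzyl(tert-butoxycarbonyl)amino]methyl}cyclobutane-1,2-diyl]bis(2-amino-1H-imidazole-1-carboxylate)
Product: 14 5,5′-{(1S,2S,3R,4R)-3,4-bis[(benzylamino)methyl]cyclobutane-1,2-diyl}bis(1H-imidazol-2-amine)
Conditions: TFA/CH2Cl2 (1:1), 0 → 25 °C
Reagents that add atoms: none
Why: Acidolysis of tert-butyl carbamates (loss of isobutene and CO2) should remove all four Boc groups in one operation, the cyclobutane and the protonated 2-aminoimidazoles being inert to TFA.

Step 9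
Reactants: 14 5,5′-{(1S,2S,3R,4R)-3,4-bis[(benzylamino)methyl]cyclobutane-1,2-diyl}bis(1H-imidazol-2-amine)
Product: 15 5,5′-[(1S,2S,3R,4R)-3,4-bis(aminomethyl)cyclobutane-1,2-diyl]bis(1H-imidazol-2-amine)
Conditions: H2 (3 bar), Pd(OH)2/C, MeOH, 40 °C
Reagents that add atoms: none
Why: Hydrogenolysis of the N-benzyl groups of the secondary benzylammonium salts should free the two primary amines, the aromatic 2-aminoimidazolium rings and the cyclobutane being stable to these conditions.

Step 10
Reactants: 15 5,5′-[(1S,2S,3R,4R)-3,4-bis(aminomethyl)cyclobutane-1,2-diyl]bis(1H-imidazol-2-amine); 16 2-(trichloroacetyl)pyrrole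
Product: 17 N,N′-{[(1R,2R,3S,4S)-3,4-bis(2-amino-1H-imidazol-5-yl)cyclobutane-1,2-diyl]bis(methylene)}bis(1H-pyrrole-2-carboxamide)
Conditions: 16 (2.2 equiv), iPr2NEt, DMF, 25 °C; reverse-phase chromatography
Reagents that add atoms: none
Why: In this haloform-type acylation each of the two primary amines attacks one molecule of the trichloromethyl ketone and expels trichloromethanide (chloroform), and they should react selectively over the far less nucleophilic 2-aminoimidazole nitrogens to give the all-trans bis-amide target.

## Compound list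

1 | (1S,2S)-cyclohex-4-ene-1,2-dicarboxylic acid | OC(=O)[C@H]1CC=CC[C@@H]1C(=O)O | starting material
2 | benzylamine | NCc1ccccc1 | starting material
3 | (1S,2S)-cyclohex-4-ene-1,2-dicarbonyl dichloride | ClC(=O)[C@H]1CC=CC[C@@H]1C(=O)Cl | intermediate
4 | (1S,2S)-N1,N2-dibenzylcyclohex-4-ene-1,2-dicarboxamide | O=C(NCc1ccccc1)[C@H]1CC=CC[C@@H]1C(=O)NCc1ccccc1 | intermediate
5 | 1,1′-[(1S,2S)-cyclohex-4-ene-1,2-diyl]bis(N-benzylmethanamine) | C(c1ccccc1)NC[C@H]1CC=CC[C@@H]1CNCc1ccccc1 | intermediate
6 | di-tert-butyl N,N′-[(1S,2S)-cyclohex-4-ene-1,2-diylbis(methylene)]bis(N-benzylcarbamate) | CC(C)(C)OC(=O)N(Cc1ccccc1)C[C@H]1CC=CC[C@@H]1CN(Cc1ccccc1)C(=O)OC(C)(C)C | intermediate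
7 | dimethyl (3S,4S)-3,4-bis{[benzyl(tert-butoxycarbonyl)amino]methyl}hexanedioate | COC(=O)C[C@H](CN(Cc1ccccc1)C(=O)OC(C)(C)C)[C@@H](CN(Cc1ccccc1)C(=O)OC(C)(C)C)CC(=O)OC | intermediate
8 | dilithium bis-enolate of 7 (enolate geometry undefined) | [Li+].[Li+].COC([O-])=C[C@H](CN(Cc1ccccc1)C(=O)OC(C)(C)C)[C@@H](CN(Cc1ccccc1)C(=O)OC(C)(C)C)C=C([O-])OC | intermediate
9 | dimethyl (1S,2S,3R,4R)-3,4-bis{[benzyl(tert-butoxycarbonyl)amino]methyl}cyclobutane-1,2-dicarboxylate (all-trans) | COC(=O)[C@H]1[C@H](CN(Cc2ccccc2)C(=O)OC(C)(C)C)[C@@H](CN(Cc2ccccc2)C(=O)OC(C)(C)C)[C@@H]1C(=O)OC | intermediate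
10 | dilithium bis(hemiketal alkoxide) from addition of chloromethyllithium to both esters of 9 (hemiketal carbons undefined) | [Li+].[Li+].COC([O-])(CCl)[C@H]1[C@H](CN(Cc2ccccc2)C(=O)OC(C)(C)C)[C@@H](CN(Cc2ccccc2)C(=O)OC(C)(C)C)[C@@H]1C([O-])(CCl)OC | intermediate
11 | di-tert-butyl N,N′-{[(1R,2R,3S,4S)-3,4-bis(chloroacetyl)cyclobutane-1,2-diyl]bis(methylene)}bis(N-benzylcarbamate) | ClCC(=O)[C@H]1[C@H](CN(Cc2ccccc2)C(=O)OC(C)(C)C)[C@@H](CN(Cc2ccccc2)C(=O)OC(C)(C)C)[C@@H]1C(=O)CCl | intermediate
12 | N-Boc-guanidine (tert-butyl N-carbamimidoylcarbamate) | CC(C)(C)OC(=O)NC(N)=N | starting material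
13 | di-tert-butyl 4,4′-[(1S,2S,3R,4R)-3,4-bis{[benzyl(tert-butoxycarbonyl)amino]methyl}cyclobutane-1,2-diyl]bis(2-amino-1H-imidazole-1-carboxylate) | CC(C)(C)OC(=O)n1cc(nc1N)[C@H]1[C@H](CN(Cc2ccccc2)C(=O)OC(C)(C)C)[C@@H](CN(Cc2ccccc2)C(=O)OC(C)(C)C)[C@@H]1c1cn(C(=O)OC(C)(C)C)c(N)n1 | intermediate
14 | 5,5′-{(1S,2S,3R,4R)-3,4-bis[(benzylamino)methyl]cyclobutane-1,2-diyl}bis(1H-imidazol-2-amine) | Nc1ncc([C@H]2[C@H](CNCc3ccccc3)[C@@H](CNCc3ccccc3)[C@@H]2c2cnc(N)[nH]2)[nH]1 | intermediate
15 | 5,5′-[(1S,2S,3R,4R)-3,4-bis(aminomethyl)cyclobutane-1,2-diyl]bis(1H-imidazol-2-amine) | Nc1ncc([C@H]2[C@H](CN)[C@@H](CN)[C@@H]2c2cnc(N)[nH]2)[nH]1 | intermediate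
16 | 2-(trichloroacetyl)pyrrole (2,2,2-trichloro-1-(1H-pyrrol-2-yl)ethan-1-one) | O=C(c1ccc[nH]1)C(Cl)(Cl)Cl | starting material
17 | N,N′-{[(1R,2R,3S,4S)-3,4-bis(2-amino-1H-imidazol-5-yl)cyclobutane-1,2-diyl]bis(methylene)}bis(1H-pyrrole-2-carboxamide) | Nc1ncc([C@H]2[C@H](CNC(=O)c3ccc[nH]3)[C@@H](CNC(=O)c3ccc[nH]3)[C@@H]2c2cnc(N)[nH]2)[nH]1 | target

## Step count and risks

Total step count: 10. Longest linear sequence: 10 steps (1 → 17).

Steps most likely to fail:

Step 5. Dieckmann condensation of incompletely enolised diester, intermolecular coupling to oligomers, or α-bromination and dehydrogenation may outrun closure of the strained ring. The fallback is a ring contraction that sets out from 7 and comes back at 9, and it makes the threatening Dieckmann reaction its first move. KOtBu in THF at 0 °C should cyclise 7 (one constitutional outcome, since 7 is C2-symmetric) to the β-keto ester methyl 4,5-bis{[benzyl(tert-butoxycarbonyl)amino]methyl}-2-oxocyclopentane-1-carboxylate F1 (aminomethyl-bearing centres as in 7). Its dianion (LiN(SiMe3)2, 2.2 equiv, THF, −78 °C) should be C-acylated at the α′-methylene by 2,2,2-trifluoroethyl trifluoroacetate to give the α′-trifluoroacetyl ketone methyl 4,5-bis{[benzyl(tert-butoxycarbonyl)amino]methyl}-2-oxo-3-(trifluoroacetyl)cyclopentane-1-carboxylate F2. Detrifluoroacetylative diazo transfer (MsN3, Et3N, MeCN/H2O) should then give the α′-diazo β-keto ester methyl 4,5-bis{[benzyl(tert-butoxycarbonyl)amino]methyl}-3-diazo-2-oxocyclopentane-1-carboxylate F3. Irradiation (hν, 300 nm) in MeOH should bring about the photochemical Wolff ring contraction, in which the ester-bearing carbon migrates to the carbene carbon and so forms the same ring bond, the ketene being trapped by methanol. NaOMe/MeOH equilibration as in step 5 should then deliver 9.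

Step 6. Premature collapse of the tetrahedral adduct may lead to double addition of the carbenoid, or the second, more hindered ester may react incompletely. The fallback sets out from 9 and comes back at 11. Both esters should acylate dimethylsulfoxonium methylide (Me3S(O)I, KOtBu, THF, reflux) to give the bis(β-keto dimethylsulfoxonium ylide) di-tert-butyl N,N′-{[(1R,2R,3S,4S)-3,4-bis[(dimethyloxosulfanylidene)acetyl]cyclobutane-1,2-diyl]bis(methylene)}bis(N-benzylcarbamate) F4. This is formed as a stabilised ylide and cannot add a second equivalent. LiCl and MsOH in THF at 65 °C should then replace the sulfoxonium group by chloride, with loss of dimethyl sulfoxide, to give 11.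

Step 7. One guanidine may be alkylated by both neighbouring chloroketones (bridging), regioisomeric N-alkylation may occur, or the chloroketone may decompose during a sluggish displacement. The fallback sets out from 11 and comes back at 14, and it builds the heterocycle in masked form. 2-Aminopyrimidine (EtOH, 80 °C) should alkylate at its ring nitrogen and condense through its amino group to give the bis(imidazo[1,2-a]pyrimidine) di-tert-butyl N,N′-{[(1R,2R,3S,4S)-3,4-bis(imidazo[1,2-a]pyrimidin-2-yl)cyclobutane-1,2-diyl]bis(methylene)}bis(N-benzylcarbamate) F5. Hydrazine hydrate in refluxing EtOH should cleave the pyrimidine rings (released as pyrazole) to the bis(2-aminoimidazole) di-tert-butyl N,N′-{[(1R,2R,3S,4S)-3,4-bis(2-amino-1H-imidazol-5-yl)cyclobutane-1,2-diyl]bis(methylene)}bis(N-benzylcarbamate) F6. TFA/CH2Cl2 should then remove the two carbamate Boc groups to give 14.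

## Further compounds

F1 | step 5 | methyl 4,5-bis{[benzyl(tert-butoxycarbonyl)amino]methyl}-2-oxocyclopentane-1-carboxylate (aminomethyl-bearing centres as in 7, C1 epimerisable) | COC(=O)C1[C@H](CN(Cc2ccccc2)C(=O)OC(C)(C)C)[C@@H](CN(Cc2ccccc2)C(=O)OC(C)(C)C)CC1=O
F2 | step 5 | methyl 4,5-bis{[benzyl(tert-butoxycarbonyl)amino]methyl}-2-oxo-3-(trifluoroacetyl)cyclopentane-1-carboxylate | COC(=O)C1[C@H](CN(Cc2ccccc2)C(=O)OC(C)(C)C)[C@@H](CN(Cc2ccccc2)C(=O)OC(C)(C)C)C(C(=O)C(F)(F)F)C1=O
F3 | step 5 | methyl 4,5-bis{[benzyl(tert-butoxycarbonyl)amino]methyl}-3-diazo-2-oxocyclopentane-1-carboxylate | COC(=O)C1[C@H](CN(Cc2ccccc2)C(=O)OC(C)(C)C)[C@@H](CN(Cc2ccccc2)C(=O)OC(C)(C)C)C(=[N+]=[N-])C1=O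
F4 | step 6 | di-tert-butyl N,N′-{[(1R,2R,3S,4S)-3,4-bis[(dimethyloxosulfanylidene)acetyl]cyclobutane-1,2-diyl]bis(methylene)}bis(N-benzylcarbamate) | CS(C)(=O)=CC(=O)[C@H]1[C@H](CN(Cc2ccccc2)C(=O)OC(C)(C)C)[C@@H](CN(Cc2ccccc2)C(=O)OC(C)(C)C)[C@@H]1C(=O)C=S(C)(C)=O
F5 | step 7 | di-tert-butyl N,N′-{[(1R,2R,3S,4S)-3,4-bis(imidazo[1,2-a]pyrimidin-2-yl)cyclobutane-1,2-diyl]bis(methylene)}bis(N-benzylcarbamate) | c1cnc2nc(cn2c1)[C@H]1[C@H](CN(Cc2ccccc2)C(=O)OC(C)(C)C)[C@@H](CN(Cc2ccccc2)C(=O)OC(C)(C)C)[C@@H]1c1cn2cccnc2n1
F6 | step 7 | di-tert-butyl N,N′-{[(1R,2R,3S,4S)-3,4-bis(2-amino-1H-imidazol-5-yl)cyclobutane-1,2-diyl]bis(methylene)}bis(N-benzylcarbamate) | Nc1ncc([C@H]2[C@H](CN(Cc3ccccc3)C(=O)OC(C)(C)C)[C@@H](CN(Cc3ccccc3)C(=O)OC(C)(C)C)[C@@H]2c2cnc(N)[nH]2)[nH]1
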